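## Retrosynthetic overview

- Late stage: the C15 aldehyde comes from allylic oxidation of the C4 isopropenyl group, the 9α-angelate from acylation, and the trans 8,12-γ-lactone (second ring) from lactonisation of an 8α,9α-diol methyl ester; everything else is one cyclohexanol.
- Key disconnection: ring bonds C5–C10 and C6–C7 are cut together, which opens the cyclohexane (first ring) to one acyclic allyl 1,3-dienyl ether carrying a 2-(methoxycarbonyl)allylboronate. Forward, a Claisen rearrangement makes C5–C10 and the aldehyde it unmasks is closed onto C7 by intramolecular allylboration.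
- Enabling feature: the carbinol ring carbon C6 is the hinge of two retrons. One is the γ,δ-unsaturated carbonyl array O=C6–C5–C10(quaternary, CH3)–C1=C2 (the vinyl group). The other is the homoallylic alcohol array HO–C6–C7–C11(=C13H2)–C12O2R (the methylene-lactone carbons). The C3=C4 isopropenyl on C5 is the second alkene of the dienyl ether.
- The chain comes from 2,3-O-isopropylidene-D-erythronolactone (C7–C10 with stereocentres C8 and C9; its dioxolane is a temporary ring). A Corey–Fuchs/methylcuprate sequence gives the (Z)-C1=C10 alkene, copper-catalysed O-vinylation the (E)-dienyl ether, and vinylalumination/borylation the allylboronate.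
- Ring order: dioxolane (present from the start, removed in step 15), then cyclohexane (step 13), then γ-lactone (step 15).

Key step: step 13

Remark: atoms are labelled by elemane numbering (C10 = quaternary ring carbon with methyl C14 and vinyl C1=C2; C5 = ring carbon bearing C4 with C3 and C15; C6–C9 continue round the ring; C11–C13 = acrylate/lactone carbons; β = the face of C14), and compounds 1, 9, 15 and 26 are assumed to be commercial.

## Route

Step 1
Reactants: 1 2,3-O-isopropylidene-D-erythronolactone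
Product: 2 2,3-O-isopropylidene-D-erythrofuranose (lactol)
Conditions: i-Bu2AlH (1.1 equiv), CH2Cl2, −78 °C; Rochelle salt work-up
Reagents that add atoms: none
Why: Partial reduction of a γ-lactone with i-Bu2AlH at −78 °C stops at the lactol because the tetrahedral aluminium hemiacetal survives until work-up, and both stereocentres come unchanged from the chiral pool.

Step 2
Reactants: 2 2,3-O-isopropylidene-D-erythrofuranose
Product: 3 [(4R,5S)-5-(2,2-dibromoethenyl)-2,2-dimethyl-1,3-dioxolan-4-yl]methanol
Conditions: CBr4, PPh3, Zn, CH2Cl2, rt (ylide preformed); then 2, 0 °C → rt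
Reagents that add atoms: carbon tetrabromide, BrC(Br)(Br)Br
Why: Ramirez–Corey–Fuchs dibromo-olefination with the preformed, non-basic ylide Ph3P=CBr2 takes the open-chain aldehyde form of the lactol, so the epimerisable cis-dioxolane α-centre never sees base and the primary hydroxyl is set free.

Step 3
Reactants: 3 dibromoalkene alcohol
Product: 4 tert-butyl{[(4R,5S)-5-(2,2-dibromoethenyl)-2,2-dimethyl-1,3-dioxolan-4-yl]methoxy}dimethylsilane
Conditions: TBSCl, imidazole, DMF, rt
Reagents that add atoms: tert-butyldimethylsilyl chloride, CC(C)(C)[Si](C)(C)Cl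
Why: Standard silylation of the primary alcohol masks the C7 hydroxyl for the organolithium and cuprate steps.

Step 4
Reactants: 4 dibromoalkene silyl ether
Product: 6 methyl 3-[(4S,5R)-5-({[tert-butyl(dimethyl)silyl]oxy}methyl)-2,2-dimethyl-1,3-dioxolan-4-yl]prop-2-ynoate, via lithium acetylide 5 (not isolated)
Conditions: n-BuLi (2.1 equiv), THF, −78 °C; then ClCO2Me, −78 → 0 °C
Reagents that add atoms: methyl chloroformate, COC(=O)Cl
Why: In the second half of the Corey–Fuchs sequence, bromine–lithium exchange and Fritsch–Buttenberg–Wiechell-type rearrangement give the lithium acetylide, which methyl chloroformate acylates to the ynoate.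

Step 5
Reactants: 6 ynoate
Product: 7 methyl (2Z)-3-[(4S,5R)-5-({[tert-butyl(dimethyl)silyl]oxy}methyl)-2,2-dimethyl-1,3-dioxolan-4-yl]but-2-enoate
Conditions: Me2CuLi (from MeLi, CuI), THF, −78 °C; NH4Cl quench at −78 °C
Reagents that add atoms: lithium dimethylcuprate Me2CuLi, [Li+].C[Cu-]C
Why: syn-Carbocupration of the ynoate at −78 °C with cold protonation places the new methyl cis to hydrogen, so the dioxolane carbon ends cis to the ester and the (Z)-trisubstituted C1=C10 alkene is fixed.

Step 6
Reactants: 7 (Z)-enoate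
Product: 8 (2Z)-3-[(4S,5R)-5-({[tert-butyl(dimethyl)silyl]oxy}methyl)-2,2-dimethyl-1,3-dioxolan-4-yl]but-2-en-1-ol
Conditions: i-Bu2AlH (2.5 equiv), CH2Cl2, −78 °C
Reagents that add atoms: none
Why: i-Bu2AlH reduces the conjugated ester in a 1,2-fashion to the allylic alcohol without touching the alkene geometry, the acetonide or the silyl ether.

Step 7
Reactants: 9 2-methylbut-1-en-3-yne
Product: 11 (1E)-1-iodo-3-methylbuta-1,3-diene, via dienylzirconocene chloride 10 (not isolated)
Conditions: Cp2Zr(H)Cl, THF, rt; then I2, 0 °C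
Reagents that add atoms: iodine, II
Why: Schwartz hydrozirconation adds Zr–H syn and anti-Markovnikov to the terminal alkyne in preference to the 1,1-disubstituted alkene, and iodinolysis with retention gives the (E)-dienyl iodide.

Step 8
Reactants: 8 (Z)-allylic alcohol; 11 (E)-dienyl iodide
Product: 12 tert-butyl(dimethyl){[(4R,5S)-2,2-dimethyl-5-[(2Z)-4-{[(1E)-3-methylbuta-1,3-dien-1-yl]oxy}but-2-en-2-yl]-1,3-dioxolan-4-yl]methoxy}silane
Conditions: CuI (10 mol %), 3,4,7,8-tetramethyl-1,10-phenanthroline (20 mol %), Cs2CO3, PhMe, 80 °C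
Reagents that add atoms: none
Why: Ullmann-type copper-catalysed C–O coupling of a vinyl iodide with a primary allylic alcohol proceeds with retention of the (E)-geometry, and 80 °C should stay below the temperature at which this trisubstituted allyl dienyl ether rearranges.

Step 9
Reactants: 12 silyl ether
Product: 13 [(4R,5S)-2,2-dimethyl-5-[(2Z)-4-{[(1E)-3-methylbuta-1,3-dien-1-yl]oxy}but-2-en-2-yl]-1,3-dioxolan-4-yl]methanol
Conditions: TBAF, THF, 0 °C
Reagents that add atoms: none
Why: Fluoride cleaves the primary silyl ether while the base-stable dienyl ether and the acetonide are untouched.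

Step 10
Reactants: 13 primary alcohol
Product: 14 (4S,5S)-2,2-dimethyl-5-[(2Z)-4-{[(1E)-3-methylbuta-1,3-dien-1-yl]oxy}but-2-en-2-yl]-1,3-dioxolane-4-carbaldehyde
Conditions: Dess–Martin periodinane, NaHCO3, CH2Cl2, 0 °C
Reagents that add atoms: none
Why: Dess–Martin oxidation buffered with NaHCO3 gives the α-alkoxy aldehyde under neutral conditions, which spares the acid-labile dienyl ether and avoids epimerisation of the cis-dioxolane centre next to the formyl group.

Step 11
Reactants: 14 aldehyde; 15 methyl propiolate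
Product: 18 methyl 2-{acetoxy[(4,5-cis)-dioxolanyl]methyl}prop-2-enoate (Morita–Baylis–Hillman acetate of 14; epimer mixture at the acetoxy carbon), via vinylalane 16 (not isolated), via aluminium alkoxide 17 (not isolated)
Conditions: i-Bu2AlH, NMO, THF, 0 °C; 15; then 14, 0 °C → rt; then Ac2O, pyridine, DMAP (cat.)
Reagents that add atoms: acetic anhydride, CC(=O)OC(C)=O
Why: Vinylalumination (hydroalumination of methyl propiolate, then 1,2-addition of the α-aluminoacrylate to the aldehyde) gives the Morita–Baylis–Hillman-type adduct at low temperature without amine base, acetylation of the aluminium alkoxide in the same flask gives the allylic acetate, and the new carbinol centre may form as a mixture because it becomes sp2 in step 12.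

Step 12
Reactants: 18 Morita–Baylis–Hillman acetate
Product: 19 methyl (2E)-3-[(4R,5S)-2,2-dimethyl-5-[(2Z)-4-{[(1E)-3-methylbuta-1,3-dien-1-yl]oxy}but-2-en-2-yl]-1,3-dioxolan-4-yl]-2-[(4,4,5,5-tetramethyl-1,3,2-dioxaborolan-2-yl)methyl]prop-2-enoate
Conditions: B2pin2, CuCl (10 mol %), Xantphos (10 mol %), KOt-Bu (10 mol %), THF, 0 °C → rt
Reagents that add atoms: bis(pinacolato)diboron, CC1(C)OB(OC1(C)C)B1OC(C)(C)C(C)(C)O1
Why: Copper-catalysed SN2' borylation of a Morita–Baylis–Hillman acetate (conjugate addition of Cu–Bpin to the acrylate, then β-elimination of acetate) should give the 2-alkoxycarbonyl allylboronate as the thermodynamically preferred isomer, with the dioxolane carbon trans to the ester and cis to CH2B as the ring closure requires, while the electron-rich dienyl ether is not a substrate for the nucleophilic boryl copper species.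

Step 13
Reactants: 19 allyl dienyl ether allylboronate
Product: 22 methyl 6β-hydroxy-8α,9α-(isopropylidenedioxy)elema-1,3,11(13)-trien-12-oate, via Claisen aldehyde 20 (not isolated), via pinacol borate 21 (not isolated)
Conditions: PhMe (5 mM), BHT (5 mol %), base-washed sealed tube, 120 °C; then pH 7 phosphate buffer, rt
Reagents that add atoms: none
Why: Proposed new method: heating triggers a chair [3,3]-sigmatropic (Claisen) shift of the allyl 1,3-dienyl ether that forms C5–C10 and unmasks the C6 aldehyde, which the tethered 2-alkoxycarbonyl allylboronate captures at once through a six-membered Zimmerman–Traxler transition state, forming C6–C7 with allyl transposition to the C11=C13 methylene. The closest known reactions are the Claisen step of allyl dienyl ethers in the prenal-acetal route to citral, tandem Claisen–ene ring closures, domino aldehyde generation/intramolecular allylboration, and the thermal allylboration of aldehydes by 2-alkoxycarbonyl allylboronates. One ring is closed, the cyclohexane C5–C6–C7–C8–C9–C10, by 6-exo-trig addition of C7 to the C6 carbonyl in a chair that is cis-fused to the dioxolane (O8 equatorial, O9 axial). C10 and C5 arise together: the chair Claisen transition state translates the (Z)-allyl and (E)-dienyl geometries into their relative configuration, and C9 fixes the face, because allylic 1,3-strain with the CH2O arm holds H9 in the alkene plane and the C8 arm of the cis-dioxolane with its acrylate unit blocks one side, so that C5 should add anti to C8. C7 is set by allylic 1,3-strain at C8 (H8 eclipsed with the CH2B arm while the tether delivers the aldehyde to the face that places C11 equatorial), and C6 by the closed transition state, in which a γ-substituent cis to CH2B gives the cis 6β-OH/7β-C11 pair. The step needs ring closure to outrun Cope rearrangement of the α-isopropenyl aldehyde and the O6 borate not to attack the ester; the intramolecular six-ring allylboration, the high dilution and the low nucleophilicity of a pinacol borate are what should secure this.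

Step 14
Reactants: 22 cyclohexanol
Product: 23 methyl 6β-(tert-butyldimethylsilyloxy)-8α,9α-(isopropylidenedioxy)elema-1,3,11(13)-trien-12-oate
Conditions: TBSOTf, 2,6-lutidine, CH2Cl2, −20 °C → rt
Reagents that add atoms: tert-butyldimethylsilyl triflate, CC(C)(C)[Si](C)(C)OS(=O)(=O)C(F)(F)F
Why: Silyl triflate/2,6-lutidine silylation protects the hindered axial 6β-hydroxyl before it can lactonise onto C12 and leaves the ester and the acetonide intact.

Step 15
Reactants: 23 silyl ether acetonide
Product: 25 6β-(tert-butyldimethylsilyloxy)-9α-hydroxyelema-1,3,11(13)-trien-12,8α-olide, via diol ester 24 (not isolated)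
Conditions: AcOH/THF/H2O (3:1:1), 45 °C; then PPTS (10 mol %), PhMe, 70 °C
Reagents that add atoms: none
Why: Acid hydrolysis of the cis-fused acetonide frees the 8α,9α-diol and acid-catalysed transesterification then closes the trans γ-lactone (5-exo-trig acyl substitution) from the equatorial 8α-hydroxyl, the only one that can reach C12 because O6 is silylated and the axial 9α-hydroxyl could only form a strained trans-bridged δ-lactone.

Step 16
Reactants: 25 lactone alcohol; 26 angelic acid
Product: 28 9α-angeloyloxy-6β-(tert-butyldimethylsilyloxy)elema-1,3,11(13)-trien-12,8α-olide, via mixed anhydride 27 (not isolated)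
Conditions: 26, 2,4,6-trichlorobenzoyl chloride, Et3N, PhMe, rt; then 25, 80 °C
Reagents that add atoms: none
Why: Acylation by the mixed anhydride of angelic acid and 2,4,6-trichlorobenzoic acid (Yamaguchi-type esterification without a nucleophilic catalyst) transfers the (Z)-2-methylbut-2-enoyl group to the only free hydroxyl, 9α-OH, under conditions known to keep an angelate from isomerising to the tiglate.

Step 17
Reactants: 28 angelate
Product: 30 9α-angeloyloxy-6β-(tert-butyldimethylsilyloxy)-15-oxoelema-1,3,11(13)-trien-12,8α-olide, via allylic alcohol 29 (not isolated)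
Conditions: SeO2 (0.3 equiv), t-BuOOH, CH2Cl2, rt; then MnO2, CH2Cl2, rt
Reagents that add atoms: tert-butyl hydroperoxide (oxygen donor, relayed by SeO2), CC(C)(C)OO
Why: Selenium dioxide allylic oxidation (ene reaction then [2,3]-sigmatropic shift) should attack only the electron-rich isopropenyl group and, following the CH3 over CH order, its methyl group, because the vinyl group has no allylic hydrogen and the methylene lactone and angelate are electron-poor, and MnO2 then takes the allylic alcohol on to the 2-substituted acrolein.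

Step 18
Reactants: 30 silyl-protected enal
Product: 31 9α-angeloyloxy-6β-hydroxy-15-oxoelema-1,3,11(13)-trien-12,8α-olide (target, 5R,6S,7S,8R,9S,10S)
Conditions: HF·pyridine, THF/pyridine, 0 °C → rt
Reagents that add atoms: none
Why: Desilylation with buffered HF·pyridine removes the TBS ether under mildly acidic, non-nucleophilic conditions that should leave the enal, the α-methylene lactone and the angelate untouched.

## Compound list

1 | 2,3-O-isopropylidene-D-erythronolactone, (3aR,6aR)-2,2-dimethyldihydrofuro[3,4-d][1,3]dioxol-4(3aH)-one | O=C1OC[C@H]2OC(C)(C)O[C@@H]12 | starting material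
2 | 2,3-O-isopropylidene-D-erythrofuranose (lactol, anomer mixture) | OC1OC[C@H]2OC(C)(C)O[C@@H]12 | intermediate
3 | [(4R,5S)-5-(2,2-dibromoethenyl)-2,2-dimethyl-1,3-dioxolan-4-yl]methanol | BrC(Br)=C[C@@H]1OC(C)(C)O[C@@H]1CO | intermediate
4 | tert-butyl{[(4R,5S)-5-(2,2-dibromoethenyl)-2,2-dimethyl-1,3-dioxolan-4-yl]methoxy}dimethylsilane | BrC(Br)=C[C@@H]1OC(C)(C)O[C@@H]1CO[Si](C)(C)C(C)(C)C | intermediate
5 | lithium acetylide Li–C≡C–[(4S,5R)-5-(TBSOCH2)-2,2-dimethyl-1,3-dioxolan-4-yl] (not isolated) | [Li]C#C[C@@H]1OC(C)(C)O[C@@H]1CO[Si](C)(C)C(C)(C)C | intermediate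
6 | methyl 3-[(4S,5R)-5-({[tert-butyl(dimethyl)silyl]oxy}methyl)-2,2-dimethyl-1,3-dioxolan-4-yl]prop-2-ynoate | COC(=O)C#C[C@@H]1OC(C)(C)O[C@@H]1CO[Si](C)(C)C(C)(C)C | intermediate
7 | methyl (2Z)-3-[(4S,5R)-5-({[tert-butyl(dimethyl)silyl]oxy}methyl)-2,2-dimethyl-1,3-dioxolan-4-yl]but-2-enoate | COC(=O)/C=C(C)\[C@@H]1OC(C)(C)O[C@@H]1CO[Si](C)(C)C(C)(C)C | intermediate
8 | (2Z)-3-[(4S,5R)-5-({[tert-butyl(dimethyl)silyl]oxy}methyl)-2,2-dimethyl-1,3-dioxolan-4-yl]but-2-en-1-ol | OC/C=C(C)\[C@@H]1OC(C)(C)O[C@@H]1CO[Si](C)(C)C(C)(C)C | intermediate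
9 | 2-methylbut-1-en-3-yne | C=C(C)C#C | starting material
10 | Cp2Zr(Cl)[(1E)-3-methylbuta-1,3-dien-1-yl] (dienylzirconocene chloride, not isolated) | C=C(C)/C=C/[Zr](Cl)(C1C=CC=C1)C1C=CC=C1 | intermediate
11 | (1E)-1-iodo-3-methylbuta-1,3-diene | C=C(C)/C=C/I | intermediate
12 | tert-butyl(dimethyl){[(4R,5S)-2,2-dimethyl-5-[(2Z)-4-{[(1E)-3-methylbuta-1,3-dien-1-yl]oxy}but-2-en-2-yl]-1,3-dioxolan-4-yl]methoxy}silane | C=C(C)/C=C/OC/C=C(C)\[C@@H]1OC(C)(C)O[C@@H]1CO[Si](C)(C)C(C)(C)C | intermediate
13 | [(4R,5S)-2,2-dimethyl-5-[(2Z)-4-{[(1E)-3-methylbuta-1,3-dien-1-yl]oxy}but-2-en-2-yl]-1,3-dioxolan-4-yl]methanol | C=C(C)/C=C/OC/C=C(C)\[C@@H]1OC(C)(C)O[C@@H]1CO | intermediate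
14 | (4S,5S)-2,2-dimethyl-5-[(2Z)-4-{[(1E)-3-methylbuta-1,3-dien-1-yl]oxy}but-2-en-2-yl]-1,3-dioxolane-4-carbaldehyde | C=C(C)/C=C/OC/C=C(C)\[C@@H]1OC(C)(C)O[C@@H]1C=O | intermediate
15 | methyl propiolate | C#CC(=O)OC | starting material
16 | i-Bu2Al–C(=CH2)CO2Me, [1-(methoxycarbonyl)ethenyl]diisobutylaluminium (not isolated) | C=C(C(=O)OC)[Al](CC(C)C)CC(C)C | intermediate
17 | i-Bu2Al alkoxide of the Morita–Baylis–Hillman-type adduct of 14 (dioxolane centres as in 14, carbinol epimers, not isolated) | C=C(C)/C=C/OC/C=C(C)\[C@@H]1OC(C)(C)O[C@@H]1C(O[Al](CC(C)C)CC(C)C)C(=C)C(=O)OC | intermediate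
18 | methyl 2-{acetoxy[(4,5-cis)-2,2-dimethyl-5-[(2Z)-4-{[(1E)-3-methylbuta-1,3-dien-1-yl]oxy}but-2-en-2-yl]-1,3-dioxolan-4-yl]methyl}prop-2-enoate (dioxolane centres as in 14, epimers at the acetoxy carbon) | C=C(C)/C=C/OC/C=C(C)\[C@@H]1OC(C)(C)O[C@@H]1C(OC(C)=O)C(=C)C(=O)OC | intermediate
19 | methyl (2E)-3-[(4R,5S)-2,2-dimethyl-5-[(2Z)-4-{[(1E)-3-methylbuta-1,3-dien-1-yl]oxy}but-2-en-2-yl]-1,3-dioxolan-4-yl]-2-[(4,4,5,5-tetramethyl-1,3,2-dioxaborolan-2-yl)methyl]prop-2-enoate | C=C(C)/C=C/OC/C=C(C)\[C@@H]1OC(C)(C)O[C@@H]1/C=C(\CB2OC(C)(C)C(C)(C)O2)C(=O)OC | intermediate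
20 | Claisen aldehyde: C6 formyl, (5S)-isopropenyl, (10S)-quaternary carbon with methyl and vinyl, dioxolane and (E)-allylboronate arm as in 19 (not isolated) | O=C[C@@H](C(C)=C)[C@](C)(C=C)[C@@H]1OC(C)(C)O[C@@H]1/C=C(\CB2OC(C)(C)C(C)(C)O2)C(=O)OC | intermediate
21 | pinacol borate (O6–Bpin) of 22 (not isolated) | C=C[C@]1(C)[C@@H]2OC(C)(C)O[C@@H]2[C@@H](C(=C)C(=O)OC)[C@@H](OB3OC(C)(C)C(C)(C)O3)[C@H]1C(C)=C | intermediate
22 | methyl 6β-hydroxy-8α,9α-(isopropylidenedioxy)elema-1,3,11(13)-trien-12-oate (5α-H, 7α-H, 10β-methyl) | C=C[C@]1(C)[C@@H]2OC(C)(C)O[C@@H]2[C@@H](C(=C)C(=O)OC)[C@@H](O)[C@H]1C(C)=C | intermediate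
23 | methyl 6β-(tert-butyldimethylsilyloxy)-8α,9α-(isopropylidenedioxy)elema-1,3,11(13)-trien-12-oate | C=C[C@]1(C)[C@@H]2OC(C)(C)O[C@@H]2[C@@H](C(=C)C(=O)OC)[C@@H](O[Si](C)(C)C(C)(C)C)[C@H]1C(C)=C | intermediate
24 | methyl 6β-(tert-butyldimethylsilyloxy)-8α,9α-dihydroxyelema-1,3,11(13)-trien-12-oate (not isolated) | C=C[C@]1(C)[C@H](O)[C@H](O)[C@@H](C(=C)C(=O)OC)[C@@H](O[Si](C)(C)C(C)(C)C)[C@H]1C(C)=C | intermediate
25 | 6β-(tert-butyldimethylsilyloxy)-9α-hydroxyelema-1,3,11(13)-trien-12,8α-olide | C=C[C@]1(C)[C@H](O)[C@@H]2OC(=O)C(=C)[C@H]2[C@@H](O[Si](C)(C)C(C)(C)C)[C@H]1C(C)=C | intermediate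
26 | angelic acid, (2Z)-2-methylbut-2-enoic acid | C/C=C(/C)C(=O)O | starting material
27 | angelic 2,4,6-trichlorobenzoic anhydride (not isolated) | C/C=C(/C)C(=O)OC(=O)c1c(Cl)cc(Cl)cc1Cl | intermediate
28 | 9α-angeloyloxy-6β-(tert-butyldimethylsilyloxy)elema-1,3,11(13)-trien-12,8α-olide | C=C[C@]1(C)[C@H](OC(=O)/C(C)=C\C)[C@@H]2OC(=O)C(=C)[C@H]2[C@@H](O[Si](C)(C)C(C)(C)C)[C@H]1C(C)=C | intermediate
29 | 9α-angeloyloxy-15-hydroxy-6β-(tert-butyldimethylsilyloxy)elema-1,3,11(13)-trien-12,8α-olide (not isolated) | C=C[C@]1(C)[C@H](OC(=O)/C(C)=C\C)[C@@H]2OC(=O)C(=C)[C@H]2[C@@H](O[Si](C)(C)C(C)(C)C)[C@H]1C(=C)CO | intermediate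
30 | 9α-angeloyloxy-6β-(tert-butyldimethylsilyloxy)-15-oxoelema-1,3,11(13)-trien-12,8α-olide | C=C[C@]1(C)[C@H](OC(=O)/C(C)=C\C)[C@@H]2OC(=O)C(=C)[C@H]2[C@@H](O[Si](C)(C)C(C)(C)C)[C@H]1C(=C)C=O | intermediate
31 | CNP0320538.1, 9α-angeloyloxy-6β-hydroxy-15-oxoelema-1,3,11(13)-trien-12,8α-olide, (5R,6S,7S,8R,9S,10S) | C=C[C@]1(C)[C@H](OC(=O)/C(C)=C\C)[C@@H]2OC(=O)C(=C)[C@H]2[C@@H](O)[C@H]1C(=C)C=O | target

## Step count and risks

Total step count: 18. Longest linear sequence: 17 steps (1 to 31 through steps 1–6 and 8–18); step 7 is a one-step side branch.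

Steps most likely to fail:

1) Step 13. The transient α-isopropenyl aldehyde may undergo Cope rearrangement (loss of the new C5–C10 bond) faster than it is trapped, and facial control at C10 may erode at 120 °C. The fallback uses known chemistry, with the sigmatropic step at low temperature and the ring closure at room temperature. It sets out from 8. Esterification with 3-methylbut-3-enoic acid (DCC, DMAP, 0 °C) would give the allyl ester F1. Ireland–Claisen rearrangement through the (Z)-silyl ketene acetal (LiN(i-Pr)2, THF/DMPU, Me3SiCl, −78 °C → rt) would give the acid F2 with the same chair-controlled C5/C10 pair. LiAlH4 reduction would give the primary alcohol F3, which would be protected as the PMB ether F4 (NaH, PMBCl). The operations of steps 9–12 (TBAF; Dess–Martin periodinane; vinylalumination/Ac2O; CuCl-catalysed borylation) would then give the alcohol F5, the aldehyde F6, the acetate F7 and the allylboronate F8. DDQ would remove the PMB group to give the hydroxy allylboronate F9. Buffered Dess–Martin oxidation at 0 °C would generate aldehyde 20 at a temperature where no Cope rearrangement occurs, so that it should close to 21 and, after work-up, come back to the route at 22.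

2) Step 16. Acylation of the hindered axial 9α-hydroxyl next to the quaternary C10 may be sluggish, and forcing it invites isomerisation of the angelate to the tiglate. The fallback builds the Z-alkene in place and sets out from 25. DCC-mediated acylation with 2-[bis(2,2,2-trifluoroethoxy)phosphoryl]propanoic acid (a small acid with no isomerisable alkene, which acylates through a ketene-like activated form) would give the phosphonopropionate ester F10. Still–Gennari olefination (KN(SiMe3)2, 18-crown-6, THF, −78 °C; acetaldehyde) would then give the (Z)-2-methylbut-2-enoate and come back to the route at 28.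

3) Step 17. The selenium ene reaction may abstract the methine hydrogen at C5 instead of a methyl hydrogen, stall at partial conversion, or over-oxidise. The fallback sets out from 28. A Schenck ene reaction with singlet oxygen (O2, hν, tetraphenylporphyrin, CH2Cl2, 0 °C) on the only electron-rich alkene bearing allylic hydrogens would give the primary allylic hydroperoxide F11. Dehydration with Ac2O/pyridine (Kornblum–DeLaMare-type) would convert it into the enal and come back to the route at 30.

## Further compounds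

F1 | step 13 | (2Z)-3-[(4S,5R)-5-({[tert-butyl(dimethyl)silyl]oxy}methyl)-2,2-dimethyl-1,3-dioxolan-4-yl]but-2-en-1-yl 3-methylbut-3-enoate | C=C(C)CC(=O)OC/C=C(C)\[C@@H]1OC(C)(C)O[C@@H]1CO[Si](C)(C)C(C)(C)C
F2 | step 13 | Ireland–Claisen acid: 2-isopropenyl-3-methyl-3-[(4S,5R)-5-(TBSOCH2)-2,2-dimethyl-1,3-dioxolan-4-yl]pent-4-enoic acid (C5 and C10 as in 20) | OC(=O)[C@@H](C(C)=C)[C@](C)(C=C)[C@@H]1OC(C)(C)O[C@@H]1CO[Si](C)(C)C(C)(C)C
F3 | step 13 | primary alcohol from reduction of F2 (C6 as CH2OH) | OC[C@@H](C(C)=C)[C@](C)(C=C)[C@@H]1OC(C)(C)O[C@@H]1CO[Si](C)(C)C(C)(C)C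
F4 | step 13 | 4-methoxybenzyl ether of F3 | COc1ccc(COC[C@@H](C(C)=C)[C@](C)(C=C)[C@@H]2OC(C)(C)O[C@@H]2CO[Si](C)(C)C(C)(C)C)cc1
F5 | step 13 | C7 primary alcohol from desilylation of F4 | COc1ccc(COC[C@@H](C(C)=C)[C@](C)(C=C)[C@@H]2OC(C)(C)O[C@@H]2CO)cc1
F6 | step 13 | C7 aldehyde from oxidation of F5 | COc1ccc(COC[C@@H](C(C)=C)[C@](C)(C=C)[C@@H]2OC(C)(C)O[C@@H]2C=O)cc1
F7 | step 13 | Morita–Baylis–Hillman acetate from F6 (epimers at the acetoxy carbon) | COc1ccc(COC[C@@H](C(C)=C)[C@](C)(C=C)[C@@H]2OC(C)(C)O[C@@H]2C(OC(C)=O)C(=C)C(=O)OC)cc1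
F8 | step 13 | (E)-2-(methoxycarbonyl)allylboronate from F7, C6 as CH2OPMB | COc1ccc(COC[C@@H](C(C)=C)[C@](C)(C=C)[C@@H]2OC(C)(C)O[C@@H]2/C=C(\CB3OC(C)(C)C(C)(C)O3)C(=O)OC)cc1
F9 | step 13 | hydroxy allylboronate (C6 as CH2OH, the alcohol corresponding to aldehyde 20) | OC[C@@H](C(C)=C)[C@](C)(C=C)[C@@H]1OC(C)(C)O[C@@H]1/C=C(\CB2OC(C)(C)C(C)(C)O2)C(=O)OC
F10 | step 16 | 9α-{2-[bis(2,2,2-trifluoroethoxy)phosphoryl]propanoyloxy}-6β-(tert-butyldimethylsilyloxy)elema-1,3,11(13)-trien-12,8α-olide | C=C[C@]1(C)[C@H](OC(=O)C(C)P(=O)(OCC(F)(F)F)OCC(F)(F)F)[C@@H]2OC(=O)C(=C)[C@H]2[C@@H](O[Si](C)(C)C(C)(C)C)[C@H]1C(C)=C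
F11 | step 17 | 9α-angeloyloxy-15-hydroperoxy-6β-(tert-butyldimethylsilyloxy)elema-1,3,11(13)-trien-12,8α-olide | C=C[C@]1(C)[C@H](OC(=O)/C(C)=C\C)[C@@H]2OC(=O)C(=C)[C@H]2[C@@H](O[Si](C)(C)C(C)(C)C)[C@H]1C(=C)COO
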